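The route is built on the fact that C2 and C3 of ring B carry the same 2,4-dioxygenated benzoyl group. The C2–C3 1,4-diketone can therefore be unfolded to a symmetric 1,3-diketone that lacks C3. The carbenoid EtZnCH2I puts this carbon back in one operation, inserting CH2 between C2 and one aroyl carbonyl (C2–C3 and C3–C(=O) form, C2–C(=O) breaks). The precursor is the heptamethyl-protected 2-(diarylmethyl)-1,3-diaryl-1,3-diketone, whose only stereocentre, C1, is set beforehand by catalytic asymmetric conjugate arylation and whose C2 is not stereogenic. Afterwards C4 is added as an enaminone carbon and closed onto ring A, C2 settles trans, and the methyl ethers are removed.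

Key step: step 4

Remark on numbering: atoms are numbered as in the target 1,2-dihydronaphthalene (C1–C4, C4a, C5–C8, C8a). Ring A is the benzo ring and ring B is C1–C2–C3–C4–C4a–C8a. The target is (1R,2S), with the C1 aryl and C2 aroyl groups trans.

Remark on protecting groups: all seven phenols are carried as methyl ethers. The two oxygens ortho to the ketones must stay alkylated until ring B is closed, because a free or easily dealkylated oxygen there would add to C4 of the enaminone and give a chromone. Methyl is inert from NaH to CF3CO2H and is still removed from all seven positions in one final operation.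

Remark on the ligand: the enantiomer of Ph-bod* that gives the (R) configuration at C1 is used in step 3. The sense is checked in the first run.

Step 1
Reactants: 1 2',4'-dimethoxyacetophenone; 2 methyl 2,4-dimethoxybenzoate
Product: 3 1,3-bis(2,4-dimethoxyphenyl)propane-1,3-dione
Conditions: NaH (2.5 equiv), THF, reflux; then 1 M HCl, 0 °C
Reagents that add atoms: none
Why: Crossed Claisen condensation, in which the sodium enolate of the methyl ketone is acylated by the non-enolisable aryl ester and the equilibrium is pulled through by deprotonation of the 1,3-diketone, released on acidification; aryl methyl ethers are inert to NaH.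

Step 2
Reactants: 3 1,3-bis(2,4-dimethoxyphenyl)propane-1,3-dione; 4 4-methoxybenzaldehyde
Product: 5 1,3-bis(2,4-dimethoxyphenyl)-2-[(4-methoxyphenyl)methylidene]propane-1,3-dione
Conditions: piperidine (0.2 equiv), AcOH (0.2 equiv), toluene, reflux, Dean–Stark trap
Reagents that add atoms: none
Why: Knoevenagel condensation of the active methylene with a non-enolisable aldehyde, driven by azeotropic removal of water; the two aroyl groups are identical, so the new C=C bond has no geometric isomers and no stereocentre forms.

Step 3
Reactants: 5 1,3-bis(2,4-dimethoxyphenyl)-2-[(4-methoxyphenyl)methylidene]propane-1,3-dione; 6 (3,4-dimethoxyphenyl)boronic acid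
Product: 7 2-[(R)-(3,4-dimethoxyphenyl)(4-methoxyphenyl)methyl]-1,3-bis(2,4-dimethoxyphenyl)propane-1,3-dione
Conditions: [RhCl(C2H4)2]2 (2.5 mol %), Ph-bod* [2,5-diphenylbicyclo[2.2.2]octa-2,5-diene, 5.5 mol %] of the appropriate handedness, KOH (0.2 equiv), 1,4-dioxane/H2O 10:1, 30–40 °C
Reagents that add atoms: none
Why: Hayashi–Miyaura conjugate arylation of a doubly activated arylidene acceptor, in which the aryl–rhodium species held by the twofold-symmetric chiral diene inserts the C=C bond from one enantioface and so sets C1, and water protonates the O-bound rhodium enolate; C2 is not stereogenic because its two aroyl groups are identical, and C1 afterwards bears no acidic hydrogen.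

Step 4
Reactants: 7 2-[(R)-(3,4-dimethoxyphenyl)(4-methoxyphenyl)methyl]-1,3-bis(2,4-dimethoxyphenyl)propane-1,3-dione; 8 diiodomethane
Product: 12 (2R)-2-[(R)-(3,4-dimethoxyphenyl)(4-methoxyphenyl)methyl]-1,4-bis(2,4-dimethoxyphenyl)butane-1,4-dione, via ethylzinc enolate 9 (not isolated), via zinc cyclopropanolate 10 (not isolated), via chain-extended ethylzinc enolate 11 (not isolated)
Conditions: Et2Zn (1.1 equiv), CH2Cl2, 0 °C to rt; EtZnCH2I (1.5 equiv, preformed from Et2Zn and 8 in CH2Cl2 at 0 °C), 0 °C to rt; sat. aq NH4Cl, −20 °C
Reagents that add atoms: none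
Why: Et2Zn deprotonates C2 of 7 to the chelated ethylzinc enolate 9, whose C2 attacks the CH2 carbon of EtZnCH2I with loss of iodide to forge C2–C3; the new C3–Zn bond then adds to one flanking carbonyl (3-exo-trig) to give the donor–acceptor cyclopropanolate 10, which collapses by cleavage of the old C2–C(=O) bond to the ketone and the new enolate 11, a net 1,2-acyl shift. The closest known reaction type is the zinc carbenoid chain extension of β-keto esters and 1,3-diketones, α-substituted ones included, to 1,4-dicarbonyl compounds. No ring of the target closes; the three-membered ring of 10 is transient. The one new stereocentre, C2, arises when 11 is protonated in the quench and is left uncontrolled (12 should form together with its C2 epimer), because C2 is equilibrated after ring B is closed, while C1 is untouched since it has no acidic hydrogen. The step needs a single insertion: the two aroyl groups are identical, so either may migrate to the same product, and the fully substituted, hindered enolate 11 should resist a second alkylation when only a small excess of EtZnCH2I is used and the quench is cold. The substrate has no alkene, and its anisole-type rings are inert to the carbenoid.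

Step 5
Reactants: 12 (2R)-2-[(R)-(3,4-dimethoxyphenyl)(4-methoxyphenyl)methyl]-1,4-bis(2,4-dimethoxyphenyl)butane-1,4-dione; 13 N,N-dimethylformamide dimethyl acetal
Product: 14 (2S)-2-[(R)-(3,4-dimethoxyphenyl)(4-methoxyphenyl)methyl]-3-[(dimethylamino)methylidene]-1,4-bis(2,4-dimethoxyphenyl)butane-1,4-dione
Conditions: neat 13 (10 equiv), 110 °C, sealed tube
Reagents that add atoms: none
Why: Enaminone formation by condensation of the amide acetal with the only α-methylene group (C3), which installs C4 at the aldehyde oxidation level; C2 is a methine and cannot condense, and any epimerisation at C2 is harmless because both epimers converge in step 6.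

Step 6
Reactants: 14 (2S)-2-[(R)-(3,4-dimethoxyphenyl)(4-methoxyphenyl)methyl]-3-[(dimethylamino)methylidene]-1,4-bis(2,4-dimethoxyphenyl)butane-1,4-dione
Product: 16 [(1R,2S)-6,7-dimethoxy-1-(4-methoxyphenyl)-1,2-dihydronaphthalene-2,3-diyl]bis[(2,4-dimethoxyphenyl)methanone], via 4-(dimethylamino)tetralin 15 (not isolated)
Conditions: CF3CO2H (10 equiv), CH2Cl2, 0 °C to rt; aq NaHCO3 wash; then DBU (0.2 equiv), CH2Cl2, rt
Reagents that add atoms: none
Why: Acid-promoted intramolecular Friedel–Crafts cyclisation of Bradsher cyclodehydration type with dimethylamine as leaving group: O-protonation of the vinylogous amide makes C4 an iminium-type electrophile, the dimethoxy-activated ring A attacks through its position para to the C7 methoxy group to form C4–C4a (the anisyl ring offers only positions meta to its methoxy group and the aroyl rings are deactivated), β-amino ketone 15 loses HNMe2 to give the conjugated C3=C4 bond, and DBU equilibrates C2 through its extended enolate to the trans arrangement while C1, which has no acidic hydrogen, keeps its configuration.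

Step 7
Reactants: 16 [(1R,2S)-6,7-dimethoxy-1-(4-methoxyphenyl)-1,2-dihydronaphthalene-2,3-diyl]bis[(2,4-dimethoxyphenyl)methanone]
Product: 17 [(1R,2S)-6,7-dihydroxy-1-(4-hydroxyphenyl)-1,2-dihydronaphthalene-2,3-diyl]bis[(2,4-dihydroxyphenyl)methanone]
Conditions: BBr3 (14 equiv), CH2Cl2, −78 °C to rt; then H2O, 0 °C, under argon
Reagents that add atoms: none
Why: Lewis acid-mediated cleavage of aryl methyl ethers, in which bromide attacks the O-methyl carbon of each boron-complexed ether and the two methoxy groups ortho to the ketones react first with chelation assistance; the molecule has no other C–O single bond, C1 has no acidic hydrogen and C2 stays in its thermodynamic trans arrangement.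

Compound list
1 | 2',4'-dimethoxyacetophenone | CC(=O)c1ccc(OC)cc1OC | starting material
2 | methyl 2,4-dimethoxybenzoate | COC(=O)c1ccc(OC)cc1OC | starting material
3 | 1,3-bis(2,4-dimethoxyphenyl)propane-1,3-dione | COc1ccc(C(=O)CC(=O)c2ccc(OC)cc2OC)c(OC)c1 | intermediate
4 | 4-methoxybenzaldehyde | COc1ccc(C=O)cc1 | starting material
5 | 1,3-bis(2,4-dimethoxyphenyl)-2-[(4-methoxyphenyl)methylidene]propane-1,3-dione | COc1ccc(C=C(C(=O)c2ccc(OC)cc2OC)C(=O)c2ccc(OC)cc2OC)cc1 | intermediate
6 | (3,4-dimethoxyphenyl)boronic acid | COc1ccc(B(O)O)cc1OC | starting material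
7 | 2-[(R)-(3,4-dimethoxyphenyl)(4-methoxyphenyl)methyl]-1,3-bis(2,4-dimethoxyphenyl)propane-1,3-dione | COc1ccc(cc1OC)[C@@H](c1ccc(OC)cc1)C(C(=O)c1ccc(OC)cc1OC)C(=O)c1ccc(OC)cc1OC | intermediate
8 | diiodomethane | ICI | starting material
9 | ethylzinc enolate of 7 (C1 as in 7; enolate geometry not specified) | COc1ccc(cc1OC)[C@@H](c1ccc(OC)cc1)C(C(=O)c1ccc(OC)cc1OC)=C(O[Zn]CC)c1ccc(OC)cc1OC | intermediate
10 | ethylzinc 1,2-bis(2,4-dimethoxyphenyl)-substituted cyclopropanolate: cyclopropane of C2 (bearing the diarylmethyl and one aroyl group), the new CH2 and the former carbonyl carbon (bearing OZnEt and its aryl group); C1 as in 7, ring stereocentres transient and not specified | COc1ccc(cc1OC)[C@@H](c1ccc(OC)cc1)C1(C(=O)c2ccc(OC)cc2OC)CC1(O[Zn]CC)c1ccc(OC)cc1OC | intermediate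
11 | ethylzinc enolate of 12 (C1 as in 7; enolate geometry not specified) | COc1ccc(cc1OC)[C@@H](c1ccc(OC)cc1)C(CC(=O)c1ccc(OC)cc1OC)=C(O[Zn]CC)c1ccc(OC)cc1OC | intermediate
12 | (2R)-2-[(R)-(3,4-dimethoxyphenyl)(4-methoxyphenyl)methyl]-1,4-bis(2,4-dimethoxyphenyl)butane-1,4-dione; expected together with its (2S) epimer, both of which converge at 16 | COc1ccc(cc1OC)[C@@H](c1ccc(OC)cc1)[C@@H](CC(=O)c1ccc(OC)cc1OC)C(=O)c1ccc(OC)cc1OC | intermediate
13 | N,N-dimethylformamide dimethyl acetal | CN(C)C(OC)OC | starting material
14 | (2S)-2-[(R)-(3,4-dimethoxyphenyl)(4-methoxyphenyl)methyl]-3-[(dimethylamino)methylidene]-1,4-bis(2,4-dimethoxyphenyl)butane-1,4-dione; same spatial arrangement at C2 as 12, C2 epimer also present, enaminone geometry labile and not specified | COc1ccc(cc1OC)[C@@H](c1ccc(OC)cc1)[C@@H](C(=CN(C)C)C(=O)c1ccc(OC)cc1OC)C(=O)c1ccc(OC)cc1OC | intermediate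
15 | [(1R)-4-(dimethylamino)-6,7-dimethoxy-1-(4-methoxyphenyl)-1,2,3,4-tetrahydronaphthalene-2,3-diyl]bis[(2,4-dimethoxyphenyl)methanone]; C2, C3 and C4 transient and not specified | O=C(C1C(N(C)C)c2cc(OC)c(OC)cc2[C@@H](c2ccc(OC)cc2)C1C(=O)c1ccc(OC)cc1OC)c1ccc(OC)cc1OC | intermediate
16 | [(1R,2S)-6,7-dimethoxy-1-(4-methoxyphenyl)-1,2-dihydronaphthalene-2,3-diyl]bis[(2,4-dimethoxyphenyl)methanone] | O=C(C1=Cc2cc(OC)c(OC)cc2[C@@H](c2ccc(OC)cc2)[C@@H]1C(=O)c1ccc(OC)cc1OC)c1ccc(OC)cc1OC | intermediate
17 | [(1R,2S)-6,7-dihydroxy-1-(4-hydroxyphenyl)-1,2-dihydronaphthalene-2,3-diyl]bis[(2,4-dihydroxyphenyl)methanone] (CNP0195549.2) | O=C(C1=Cc2cc(O)c(O)cc2[C@@H](c2ccc(O)cc2)[C@@H]1C(=O)c1ccc(O)cc1O)c1ccc(O)cc1O | target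

Total step count: 7
Longest linear sequence: 7 steps (1 → 3 → 5 → 7 → 12 → 14 → 16 → 17)

Steps most likely to fail

1. Step 4 (key step). C-alkylation of the congested enolate 9 may stall, since a quaternary C2 must form beside the diarylmethyl group, or enolate 11 may take up a second carbenoid and end as a cyclopropanol. The fallback sets out from 7 and comes back at 12. Retro-Claisen cleavage of 7 with KOH in aqueous EtOH removes one aroyl group as 2,4-dimethoxybenzoic acid and should give (3R)-3-(3,4-dimethoxyphenyl)-1-(2,4-dimethoxyphenyl)-3-(4-methoxyphenyl)propan-1-one F1. Its lithium enolate (LiN(SiMe3)2, THF, −78 °C) is alkylated with commercial 2-bromo-1-(2,4-dimethoxyphenyl)ethan-1-one, which attaches C3 and the second aroyl group in one operation and gives 12 as a C2 epimer mixture. C1 is untouched because it has no acidic hydrogen.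

2. Step 6. The protonated enaminone may be too weak an electrophile, so that ring closure onto ring A is slower than acid-induced cyclodehydration of the 1,4-dicarbonyl array to a furan. The fallback sets out from 12 and comes back at 16, and brings in C4 as an acetal carbon. Dialkoxymethylation of C3 (HC(OMe)3, BF3·OEt2, then i-Pr2NEt, CH2Cl2, −78 °C) should give 2-[(R)-(3,4-dimethoxyphenyl)(4-methoxyphenyl)methyl]-3-(dimethoxymethyl)-1,4-bis(2,4-dimethoxyphenyl)butane-1,4-dione F2. Me3SiOTf in CH2Cl2 at −78 °C ionises the acetal to a methoxycarbenium ion at C4, a much stronger electrophile, which ring A captures at low temperature to give [(1R)-4,6,7-trimethoxy-1-(4-methoxyphenyl)-1,2,3,4-tetrahydronaphthalene-2,3-diyl]bis[(2,4-dimethoxyphenyl)methanone] F3. DBU then eliminates methanol across C3–C4 (E1cB) and equilibrates C2, giving 16.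

3. Step 3. Turnover may be slow because the hindered, donor-substituted acceptor inserts sluggishly and the product can hold rhodium as a chelated enolate, which would allow protodeboronation and erode facial selectivity. The fallback sets out from 1 and 4 and comes back at 7. Claisen–Schmidt condensation of 1 with 4 (KOH, EtOH) gives (E)-1-(2,4-dimethoxyphenyl)-3-(4-methoxyphenyl)prop-2-en-1-one F4. Conjugate arylation of this chalcone with 6 under [RhCl(C2H4)2]2 and (R,R)-Ph-bod*, a standard substrate class for the reaction, sets C1 and gives ketone F1, the compound of the first fallback; if the first run on F4 gives the enantiomer of F1, the (S,S) ligand is used instead. Soft-enolisation C-acylation (MgBr2·OEt2, i-Pr2NEt, 2,4-dimethoxybenzoyl chloride, CH2Cl2) then installs the second aroyl group and gives 7.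

Further compounds
F1 | step 4 | (3R)-3-(3,4-dimethoxyphenyl)-1-(2,4-dimethoxyphenyl)-3-(4-methoxyphenyl)propan-1-one | COc1ccc(cc1OC)[C@@H](c1ccc(OC)cc1)CC(=O)c1ccc(OC)cc1OC
F2 | step 6 | 2-[(R)-(3,4-dimethoxyphenyl)(4-methoxyphenyl)methyl]-3-(dimethoxymethyl)-1,4-bis(2,4-dimethoxyphenyl)butane-1,4-dione (mixture at C2 and C3) | COc1ccc(cc1OC)[C@@H](c1ccc(OC)cc1)C(C(C(OC)OC)C(=O)c1ccc(OC)cc1OC)C(=O)c1ccc(OC)cc1OC
F3 | step 6 | [(1R)-4,6,7-trimethoxy-1-(4-methoxyphenyl)-1,2,3,4-tetrahydronaphthalene-2,3-diyl]bis[(2,4-dimethoxyphenyl)methanone] (mixture at C2, C3 and C4) | O=C(C1C(OC)c2cc(OC)c(OC)cc2[C@@H](c2ccc(OC)cc2)C1C(=O)c1ccc(OC)cc1OC)c1ccc(OC)cc1OC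
F4 | step 3 | (E)-1-(2,4-dimethoxyphenyl)-3-(4-methoxyphenyl)prop-2-en-1-one | COc1ccc(/C=C/C(=O)c2ccc(OC)cc2OC)cc1
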